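**Plan**
- Numbering: coumarin numbers, unprimed in the 4,7-dimethoxy half (benzene ring A) and primed in the 7'-hydroxy half (benzene ring B). The halves meet at C8–C6'.
- Enabling feature: O1, C2, C3, C4(OMe), C4a and C8a together are a 4-methoxy-2-pyrone. C8 is the carbon attached to pyrone C6, and C4a is pyrone C5. As a CH2 group, C8 is acidified by both the pyrone and ring B, and C7, C6, C5 and the 5-methyl map onto an acetoacetyl unit.
- Cuts, in retrosynthetic order: 4'-O–CH3; O1'–C2' and C2'–C3' (one carbonate carbon); C4a'–C4' (acetyl); C4a–C5 and C7–C8 of ring A; last C8–C6', which at the carbinol level is an aryl-to-aldehyde bond.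
- Forward: ring B (orcinol) and the pyrone ring are bought. An aryllithium adds to the pyrone-6-carbaldehyde (C8–C6'), ring A grows around C8 in one flask, and the primed pyranone closes last.
- Stereochemistry: the target has no stereocentre. The hindered C8–C6' axis arises together with ring A and is not controlled.

Key step: step 6

Assumption: the target SMILES carries no axial descriptor, so the racemic mixture of atropisomers is taken as the goal.

**Step 1**
Reactants: 1 orcinol (5-methylbenzene-1,3-diol); 2 benzyl bromide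
Product: 3 1,3-bis(benzyloxy)-5-methylbenzene
Conditions: 2 (2.2 equiv), K2CO3, DMF, 60 °C
Reagents that add atoms: none
Why: Williamson ether synthesis on both phenols installs benzyl groups that should tolerate organolithium, acid and amide base and later leave together by hydrogenolysis.

**Step 2**
Reactants: 3 1,3-bis(benzyloxy)-5-methylbenzene
Product: 4 1,5-bis(benzyloxy)-2-bromo-3-methylbenzene
Conditions: NBS (1.0 equiv), MeCN, 0 °C, dark
Reagents that add atoms: N-bromosuccinimide, O=C1CCC(=O)N1Br
Why: Electrophilic aromatic bromination in a polar solvent should go para to one benzyloxy group and next to the methyl group, as is usual for 3,5-dialkoxytoluenes, because the site between the two ethers is the most shielded.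

**Step 3**
Reactants: 5 4-methoxy-6-methyl-2H-pyran-2-one
Product: 6 4-methoxy-2-oxo-2H-pyran-6-carbaldehyde
Conditions: SeO2, 1,4-dioxane, 160 °C, sealed tube
Reagents that add atoms: selenium dioxide, O=[Se]=O
Why: Riley oxidation of the allylic-type 6-methyl group to the aldehyde is an established reaction of this pyrone.

**Step 4**
Reactants: 4 1,5-bis(benzyloxy)-2-bromo-3-methylbenzene; 6 4-methoxy-2-oxo-2H-pyran-6-carbaldehyde
Product: 8 6-{[2,4-bis(benzyloxy)-6-methylphenyl](hydroxy)methyl}-4-methoxy-2H-pyran-2-one (racemic), via aryllithium 7 (not isolated)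
Conditions: n-BuLi, THF, −78 °C; 6 in THF, −78 °C; AcOH quench
Reagents that add atoms: none
Why: Bromine–lithium exchange and 1,2-addition of the aryllithium to the aldehyde, which at −78 °C is far more electrophilic than the pyrone lactone, make the C8–C6' bond; the carbinol carbon forms as a racemate and loses its stereogenicity in step 5.

**Step 5**
Reactants: 8 6-{[2,4-bis(benzyloxy)-6-methylphenyl](hydroxy)methyl}-4-methoxy-2H-pyran-2-one
Product: 9 6-[2,4-bis(benzyloxy)-6-methylbenzyl]-4-methoxy-2H-pyran-2-one
Conditions: Et3SiH, CF3CO2H, CH2Cl2, 0 °C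
Reagents that add atoms: none
Why: Ionic hydrogenation should be easy because the ortho and para benzyloxy groups assist ionization of the carbinol, while the pyrone and the benzyl ethers are inert at 0 °C.

**Step 6**
Reactants: 9 6-[2,4-bis(benzyloxy)-6-methylbenzyl]-4-methoxy-2H-pyran-2-one; 10 ethyl 2-(2-methyl-1,3-dioxolan-2-yl)acetate
Product: 15 8-[2,4-bis(benzyloxy)-6-methylphenyl]-7-hydroxy-4-methoxy-5-methylcoumarin, via lithium anion 11 (not isolated), via keto ketal 12 (not isolated), via diketone 13 (not isolated), via aldol 14 (not isolated)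
Conditions: LiN(SiMe3)2 (1.05 equiv), THF, −78 °C; 10 (1.3 equiv); LiN(SiMe3)2 (1.1 equiv, slow addition), −78 → 0 °C; then MeOH, conc. aq HCl, 0 → 50 °C, same flask
Reagents that add atoms: none
Why: Proposed new method: LiN(SiMe3)2 takes a proton only from the CH2 group flanked by pyrone C6 and ring B, anion 11 attacks the ester carbonyl of 10 in a crossed Claisen acylation (C7–C8), and the second portion of base stores 12 as its enolate, which pulls the equilibrium forward while keeping free amide, and hence enolization of 10, low. Acid then cleaves the dioxolane, the C7 ketone of 13 enolizes towards C8 so that pyrone C5 becomes the terminus of a dienol that is also pushed by O1, and this carbon adds to the protonated methyl ketone (C4a–C5) to give 14, whose dehydration and tautomerization to the 7-phenol make the sequence irreversible. Ring A thus closes in a 6-(enolendo)-exo-trig aldol mode. The closest known reaction types are the side-chain acylation of lithiated 4-methoxy-6-methyl-2-pyrone by esters, the acylation of ketone polyanions by this same ketal ester, and the aldol aromatization of 6-(2,4-dioxoalkyl)-2-pyrones and diketo-dioxinones to resorcinol derivatives; what has not been shown is a nucleophilic carbon that already bears a di-ortho-substituted aryl group and the merger of all events in one flask. Two selectivities are needed: deprotonation and acylation at the benzylic carbon rather than at C3, secured by the double activation of that CH2 and by a base too weak to metalate C3–H, and closure at C5 only, secured because no other pyrone carbon reaches the ketone through a six-membered transition state; methanol as cosolvent makes any acid-induced exchange of the 4-methoxy group degenerate. No stereocentre survives, since those of 12 to 14 vanish on aromatization, and the C8–C6' axis forms as a racemate.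

**Step 7**
Reactants: 15 8-[2,4-bis(benzyloxy)-6-methylphenyl]-7-hydroxy-4-methoxy-5-methylcoumarin
Product: 16 8-[2,4-bis(benzyloxy)-6-methylphenyl]-4,7-dimethoxy-5-methylcoumarin
Conditions: MeI, K2CO3, DMF, 23 °C
Reagents that add atoms: iodomethane, CI
Why: Williamson methylation of the only free hydroxyl group fixes the 7-methoxy group while both ring B oxygens are still masked.

**Step 8**
Reactants: 16 8-[2,4-bis(benzyloxy)-6-methylphenyl]-4,7-dimethoxy-5-methylcoumarin
Product: 17 8-(2,4-dihydroxy-6-methylphenyl)-4,7-dimethoxy-5-methylcoumarin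
Conditions: H2 (1 atm), Pd/C, EtOAc–MeOH, 23 °C
Reagents that add atoms: none
Why: Catalytic hydrogenolysis should remove both benzyl ethers, and the C3–C4 double bond of a 4-alkoxycoumarin is not reduced under these mild conditions.

**Step 9**
Reactants: 17 8-(2,4-dihydroxy-6-methylphenyl)-4,7-dimethoxy-5-methylcoumarin
Product: 18 8-(3-acetyl-4,6-dihydroxy-2-methylphenyl)-4,7-dimethoxy-5-methylcoumarin
Conditions: AcOH, BF3·OEt2, 85 °C; aq NaOAc quench
Reagents that add atoms: acetic acid, CC(=O)O
Why: Friedel–Crafts (Nencki-type) C-acetylation should pick the resorcinol ring B as by far the most electron-rich arene and enter at C4a', para to the 7'-hydroxyl and ortho to the other, just as orcinol gives 2,4-dihydroxy-6-methylacetophenone and not the isomer acylated between the hydroxyls.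

**Step 10**
Reactants: 18 8-(3-acetyl-4,6-dihydroxy-2-methylphenyl)-4,7-dimethoxy-5-methylcoumarin
Product: 20 4',7'-dihydroxy-4,7-dimethoxy-5,5'-dimethyl-8,6'-bicoumarin, via keto ester 19 (not isolated)
Conditions: NaH (5 equiv), dimethyl carbonate, toluene, 100 °C; aq HCl work-up
Reagents that add atoms: dimethyl carbonate, COC(=O)OC
Why: Claisen C-methoxycarbonylation of the methyl ketone enolate and lactonization by the ortho phenoxide is the standard 4-hydroxycoumarin synthesis from 2-hydroxyacetophenones, and the dimethyl ester is chosen so that alkoxide exchange at C4 of the finished half is degenerate.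

**Step 11**
Reactants: 20 4',7'-dihydroxy-4,7-dimethoxy-5,5'-dimethyl-8,6'-bicoumarin
Product: 21 7'-hydroxy-4,4',7-trimethoxy-5,5'-dimethyl-8,6'-bicoumarin (CNP0113839.0)
Conditions: MeOH, conc. H2SO4 (10 vol %), reflux
Reagents that add atoms: methanol, CO
Why: Acid-catalysed, Fischer-type etherification touches only the vinylogous acid 4'-OH by addition–elimination, leaves the true phenol at C7' free, and would also restore any 4-methoxy group lost in steps 9 or 10.

**Compound list**
1 | orcinol (5-methylbenzene-1,3-diol) | Cc1cc(O)cc(O)c1 | starting material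
2 | benzyl bromide | BrCc1ccccc1 | starting material
3 | 1,3-bis(benzyloxy)-5-methylbenzene | Cc1cc(OCc2ccccc2)cc(OCc2ccccc2)c1 | intermediate
4 | 1,5-bis(benzyloxy)-2-bromo-3-methylbenzene | Cc1cc(OCc2ccccc2)cc(OCc2ccccc2)c1Br | intermediate
5 | 4-methoxy-6-methyl-2H-pyran-2-one | COC1=CC(=O)OC(C)=C1 | starting material
6 | 4-methoxy-2-oxo-2H-pyran-6-carbaldehyde | COC1=CC(=O)OC(C=O)=C1 | intermediate
7 | [2,4-bis(benzyloxy)-6-methylphenyl]lithium (not isolated) | [Li]c1c(C)cc(OCc2ccccc2)cc1OCc1ccccc1 | intermediate
8 | 6-{[2,4-bis(benzyloxy)-6-methylphenyl](hydroxy)methyl}-4-methoxy-2H-pyran-2-one (racemic) | COC1=CC(=O)OC(C(O)c2c(C)cc(OCc3ccccc3)cc2OCc2ccccc2)=C1 | intermediate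
9 | 6-[2,4-bis(benzyloxy)-6-methylbenzyl]-4-methoxy-2H-pyran-2-one | COC1=CC(=O)OC(Cc2c(C)cc(OCc3ccccc3)cc2OCc2ccccc2)=C1 | intermediate
10 | ethyl 2-(2-methyl-1,3-dioxolan-2-yl)acetate | CCOC(=O)CC1(C)OCCO1 | starting material
11 | lithium salt of 9 deprotonated at the benzylic carbon (not isolated) | [Li+].COC1=CC(=O)OC([CH-]c2c(C)cc(OCc3ccccc3)cc2OCc2ccccc2)=C1 | intermediate
12 | 6-{1-[2,4-bis(benzyloxy)-6-methylphenyl]-3-(2-methyl-1,3-dioxolan-2-yl)-2-oxopropyl}-4-methoxy-2H-pyran-2-one (racemic, not isolated) | COC1=CC(=O)OC(C(C(=O)CC2(C)OCCO2)c2c(C)cc(OCc3ccccc3)cc2OCc2ccccc2)=C1 | intermediate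
13 | 1-[2,4-bis(benzyloxy)-6-methylphenyl]-1-(4-methoxy-2-oxo-2H-pyran-6-yl)pentane-2,4-dione (racemic, not isolated) | COC1=CC(=O)OC(C(C(=O)CC(C)=O)c2c(C)cc(OCc3ccccc3)cc2OCc2ccccc2)=C1 | intermediate
14 | 8-[2,4-bis(benzyloxy)-6-methylphenyl]-5-hydroxy-4-methoxy-5-methyl-5,6-dihydro-4aH-chromene-2,7-dione (stereoisomer mixture, not isolated) | COC1=CC(=O)OC2=C(c3c(C)cc(OCc4ccccc4)cc3OCc3ccccc3)C(=O)CC(C)(O)C12 | intermediate
15 | 8-[2,4-bis(benzyloxy)-6-methylphenyl]-7-hydroxy-4-methoxy-5-methylcoumarin | COc1cc(=O)oc2c(-c3c(C)cc(OCc4ccccc4)cc3OCc3ccccc3)c(O)cc(C)c12 | intermediate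
16 | 8-[2,4-bis(benzyloxy)-6-methylphenyl]-4,7-dimethoxy-5-methylcoumarin | COc1cc(=O)oc2c(-c3c(C)cc(OCc4ccccc4)cc3OCc3ccccc3)c(OC)cc(C)c12 | intermediate
17 | 8-(2,4-dihydroxy-6-methylphenyl)-4,7-dimethoxy-5-methylcoumarin | COc1cc(=O)oc2c(-c3c(C)cc(O)cc3O)c(OC)cc(C)c12 | intermediate
18 | 8-(3-acetyl-4,6-dihydroxy-2-methylphenyl)-4,7-dimethoxy-5-methylcoumarin | COc1cc(=O)oc2c(-c3c(C)c(C(C)=O)c(O)cc3O)c(OC)cc(C)c12 | intermediate
19 | methyl 3-[3-(4,7-dimethoxy-5-methyl-2-oxo-2H-chromen-8-yl)-4,6-dihydroxy-2-methylphenyl]-3-oxopropanoate (not isolated) | COc1cc(=O)oc2c(-c3c(C)c(C(=O)CC(=O)OC)c(O)cc3O)c(OC)cc(C)c12 | intermediate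
20 | 4',7'-dihydroxy-4,7-dimethoxy-5,5'-dimethyl-8,6'-bicoumarin | COc1cc(C)c2c(OC)cc(=O)oc2c1-c1c(O)cc2oc(=O)cc(O)c2c1C | intermediate
21 | 7'-hydroxy-4,4',7-trimethoxy-5,5'-dimethyl-8,6'-bicoumarin (CNP0113839.0, racemic axis) | COc1cc(C)c2c(OC)cc(=O)oc2c1-c1c(O)cc2oc(=O)cc(OC)c2c1C | target

**Step count**
- Total step count: 11.
- Longest linear sequence: 10 (steps 1, 2 and 4 to 11). Step 3 is a one-step side branch.

**Steps most likely to fail**

**Step 6.**
- The amide base may enolize ester 10, after which a ketal oxygen is expelled by β-elimination.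
- The crowded, well-stabilized anion 11 may attack the ester too slowly.
- In the acid phase the enol oxygen of the diketone may add to pyrone C6 and open the lactone faster than C5 attacks the ketone.

The fallback sets out from 9 and 10, comes back at 15, and uses only known reaction types. Ester 10 is reduced with i-Bu2AlH in CH2Cl2 at −78 °C to (2-methyl-1,3-dioxolan-2-yl)acetaldehyde F1. Anion 11, made with one equivalent of LiN(SiMe3)2, adds to it at −78 °C in the aldol-type addition that is routine for lithiated 6-alkyl-4-methoxy-2-pyrones and needs no second equivalent of base. This gives 6-{1-[2,4-bis(benzyloxy)-6-methylphenyl]-2-hydroxy-3-(2-methyl-1,3-dioxolan-2-yl)propyl}-4-methoxy-2H-pyran-2-one F2. Dess–Martin periodinane oxidizes the alcohol to keto ketal 12, which is now isolated. Pyridinium p-toluenesulfonate in wet acetone frees diketone 13. Et3N in CH2Cl2 brings about the aldol closure to 14 under the mild basic conditions used for diketo-dioxinones, and HCl in MeOH dehydrates 14 to 15.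

**Step 9.**
- Acylation may occur at C8' between the two hydroxyl groups.
- O-acetates may fail to migrate.
- Hot BF3·OEt2/AcOH may cleave the 4-methoxy group by acidolysis.

The fallback sets out from 16, comes back at 18, and replaces electrophilic acylation by halogenation and cross-coupling. NBS in MeCN at 0 °C should brominate ring B of the dibenzyl ether para to the 7'-benzyloxy group, because the site between two benzyloxy groups is shielded. This gives 8-[4,6-bis(benzyloxy)-3-bromo-2-methylphenyl]-4,7-dimethoxy-5-methylcoumarin F3. Stille coupling with tributyl(1-ethoxyvinyl)stannane (Pd(PPh3)4, toluene, 110 °C) gives 8-[4,6-bis(benzyloxy)-3-(1-ethoxyvinyl)-2-methylphenyl]-4,7-dimethoxy-5-methylcoumarin F4. Aqueous HCl (1 M) in THF hydrolyses the enol ether to 8-[3-acetyl-4,6-bis(benzyloxy)-2-methylphenyl]-4,7-dimethoxy-5-methylcoumarin F5. Hydrogenolysis as in step 8 then gives 18.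

**Step 10.**
- Intermolecular acylation may be sluggish because the enolate's acetyl group is twisted between two ortho substituents.
- Carbonate formation at the 7'-phenoxide may consume reagent.
- Hot alkoxide may attack the finished lactone or its 4-methoxy group.

The fallback sets out from 18, comes back at 20, and makes the C–C bond intramolecularly at low temperature. Methyl chloroformate, Et3N and DMAP in CH2Cl2 give the bis(methyl carbonate) of 18 F6. LiN(SiMe3)2 (2.5 equiv) in THF, −78 → 0 °C, makes the ketone enolate, which attacks the neighbouring carbonate in a Baker–Venkataraman-type acyl transfer and closes the lactone. This gives the 7'-O-methoxycarbonyl derivative of 20 F7. K2CO3 in MeOH at 23 °C removes the remaining carbonate to give 20.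

**Further compounds**
F1 | step 6 | (2-methyl-1,3-dioxolan-2-yl)acetaldehyde | O=CCC1(C)OCCO1
F2 | step 6 | 6-{1-[2,4-bis(benzyloxy)-6-methylphenyl]-2-hydroxy-3-(2-methyl-1,3-dioxolan-2-yl)propyl}-4-methoxy-2H-pyran-2-one (diastereomer mixture) | COC1=CC(=O)OC(C(C(O)CC2(C)OCCO2)c2c(C)cc(OCc3ccccc3)cc2OCc2ccccc2)=C1
F3 | step 9 | 8-[4,6-bis(benzyloxy)-3-bromo-2-methylphenyl]-4,7-dimethoxy-5-methylcoumarin | COc1cc(=O)oc2c(-c3c(C)c(Br)c(OCc4ccccc4)cc3OCc3ccccc3)c(OC)cc(C)c12
F4 | step 9 | 8-[4,6-bis(benzyloxy)-3-(1-ethoxyvinyl)-2-methylphenyl]-4,7-dimethoxy-5-methylcoumarin | COc1cc(=O)oc2c(-c3c(C)c(C(=C)OCC)c(OCc4ccccc4)cc3OCc3ccccc3)c(OC)cc(C)c12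
F5 | step 9 | 8-[3-acetyl-4,6-bis(benzyloxy)-2-methylphenyl]-4,7-dimethoxy-5-methylcoumarin | COc1cc(=O)oc2c(-c3c(C)c(C(C)=O)c(OCc4ccccc4)cc3OCc3ccccc3)c(OC)cc(C)c12
F6 | step 10 | bis(methyl carbonate) of 18 | COc1cc(=O)oc2c(-c3c(C)c(C(C)=O)c(OC(=O)OC)cc3OC(=O)OC)c(OC)cc(C)c12
F7 | step 10 | 7'-O-methoxycarbonyl derivative of 20 | COc1cc(C)c2c(OC)cc(=O)oc2c1-c1c(OC(=O)OC)cc2oc(=O)cc(O)c2c1C
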